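**Retrosynthetic overview**

1. The plan rests on the carbocyclic ring of the chroman (C4a, C5, C6, C7, C8, C8a): C5 carries the benzofuran-2-yl group, its neighbours C6 and C4a each carry a prenyl unit (free at C6, cyclised through C4 at C4a), and C7 and C8a carry oxygen. This is the pattern left when a 1-acyl-2,6-dialkylhexane-1,3,5-trione closes by aldol condensation.
2. Chroman O1–C2 bond: opened to a symmetric 3,5-dihydroxy-2,6-diprenylphenyl ring (selenoetherification of one of two equivalent phenol–prenyl pairs, deselenation, desilylation).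
3. Resorcinol ring: C1–C6 aldol/dehydration of a benzofuran-2-yl triketone, made by Claisen acylation of the dianion of doubly prenylated acetylacetone with a benzofuran-2-carboxylate.
4. Benzofuran: salicylaldehyde plus ethyl bromoacetate; the (R)-3-methylbut-3-en-2-yl group comes from an aryl boronic ester by lithiation–borylation and Zweifel olefination; the arene comes from phloroglucinol with one acetal-protected oxygen as ortho director.
5. Ring order: furan ring (step 7), resorcinol benzene ring (step 10), pyran ring (step 11).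

Key step: step 10

Remark on the chemistry: ethyl 2,4,6-triisopropylbenzoate and (+)-sparteine are taken as purchasable. Di- and triketones are drawn in their keto forms. The two benzofuran phenol oxygens are carried as triisopropylsilyl ethers, which tolerate the organolithium and alkoxide steps and leave with fluoride at the end.

**Route**

Step 1
Reactants: 1 phloroglucinol
Product: 2 3,5-bis(triisopropylsilyloxy)phenol
Conditions: i-Pr3SiCl (2.0 equiv), imidazole, DMF, 0 °C → rt
Reagents that add atoms: triisopropylsilyl chloride, CC(C)[Si](Cl)(C(C)C)C(C)C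
Why: Imidazole-promoted silyl ether formation; with two equivalents of the bulky chlorosilane the bis-ether should be the main product, and the mono- and tris-ethers are separable and can be recycled.

Step 2
Reactants: 2 3,5-bis(triisopropylsilyloxy)phenol
Product: 3 1-(methoxymethoxy)-3,5-bis(triisopropylsilyloxy)benzene
Conditions: MOMCl, i-Pr2NEt, CH2Cl2, 0 °C → rt
Reagents that add atoms: chloromethyl methyl ether, COCCl
Why: O-Alkylation of the remaining phenol by the chloromethyl ether gives the methoxymethyl acetal, the only ortho-directing group on the ring.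

Step 3
Reactants: 3 1-(methoxymethoxy)-3,5-bis(triisopropylsilyloxy)benzene
Product: 5 2-[2-(methoxymethoxy)-4,6-bis(triisopropylsilyloxy)phenyl]-4,4,5,5-tetramethyl-1,3,2-dioxaborolane, via 2-lithio aryl ether 4 (not isolated)
Conditions: s-BuLi, TMEDA, THF, −78 °C; i-PrOBpin, −78 °C → rt; aq. NH4Cl
Reagents that add atoms: 2-isopropoxy-4,4,5,5-tetramethyl-1,3,2-dioxaborolane, CC(C)OB1OC(C)(C)C(C)(C)O1
Why: Directed ortho-metalation: s-BuLi/TMEDA is guided by the methoxymethoxy group to the adjacent ring carbon (the bulky silyloxy groups do not direct), and the aryllithium is trapped by the borate at −78 °C, below the temperature of silyl migration from oxygen to carbon.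

Step 4
Reactants: 5 2-[2-(methoxymethoxy)-4,6-bis(triisopropylsilyloxy)phenyl]-4,4,5,5-tetramethyl-1,3,2-dioxaborolane; 6 ethyl 2,4,6-triisopropylbenzoate
Product: 9 (S)-2-{1-[2-(methoxymethoxy)-4,6-bis(triisopropylsilyloxy)phenyl]ethyl}-4,4,5,5-tetramethyl-1,3,2-dioxaborolane, via (R)-1-lithioethyl triisopropylbenzoate 7 (not isolated), via lithium boronate complex 8 (not isolated)
Conditions: 6, s-BuLi, (+)-sparteine, Et2O, −78 °C; then 5, −78 °C → 35 °C; aq. NH4Cl
Reagents that add atoms: none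
Why: Lithiation–borylation (sparteine-mediated enantioselective deprotonation, then stereospecific 1,2-metallate rearrangement): s-BuLi/(+)-sparteine removes the pro-R hydrogen to give the (R)-lithiated ester, which adds to boron with retention, and the aryl group then migrates anti to the departing carboxylate with inversion, which sets the (S) boronic ester.

Step 5
Reactants: 9 (S)-2-{1-[2-(methoxymethoxy)-4,6-bis(triisopropylsilyloxy)phenyl]ethyl}-4,4,5,5-tetramethyl-1,3,2-dioxaborolane; 10 2-bromopropene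
Product: 14 (R)-1-(methoxymethoxy)-2-(3-methylbut-3-en-2-yl)-3,5-bis(triisopropylsilyloxy)benzene, via isopropenyllithium 11 (not isolated), via lithium alkenylboronate 12 (not isolated), via iodoalkyl boronic ester 13 (not isolated)
Conditions: 10, t-BuLi (2 equiv per bromide), THF, −78 °C; then 9, −78 °C; I2, MeOH, −78 °C; NaOMe, MeOH, −78 °C → rt
Reagents that add atoms: none
Why: Zweifel olefination: iodination of the alkenyl boronate triggers 1,2-migration of the secondary benzylic group with retention at the migrating carbon, and methoxide-induced anti elimination of boron and iodide gives the 1,1-disubstituted alkene, so the (S) boronic ester becomes the (R) hydrocarbon centre (the descriptor changes only because the priorities change).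

Step 6
Reactants: 14 (R)-1-(methoxymethoxy)-2-(3-methylbut-3-en-2-yl)-3,5-bis(triisopropylsilyloxy)benzene
Product: 17 (R)-2-hydroxy-3-(3-methylbut-3-en-2-yl)-4,6-bis(triisopropylsilyloxy)benzaldehyde, via 6-lithio arene 15 (not isolated), via methoxymethyl-protected aldehyde 16 (not isolated)
Conditions: s-BuLi, TMEDA, THF, −78 °C; DMF, −78 → 0 °C; then HCl (3 M aq.), MeOH, rt
Reagents that add atoms: N,N-dimethylformamide, CN(C)C=O
Why: A second directed ortho-metalation at the only remaining position next to the acetal, formylation with DMF, and acid-catalysed acetal exchange of the methoxymethyl ether that is now ortho to the aldehyde, under dilute methanolic HCl that leaves the aryl silyl ethers and the alkene alone.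

Step 7
Reactants: 17 (R)-2-hydroxy-3-(3-methylbut-3-en-2-yl)-4,6-bis(triisopropylsilyloxy)benzaldehyde; 18 ethyl bromoacetate
Product: 20 ethyl (R)-7-(3-methylbut-3-en-2-yl)-4,6-bis(triisopropylsilyloxy)benzofuran-2-carboxylate, via aryloxyacetate 19 (not isolated)
Conditions: K2CO3, MeCN, 60 °C; then DBU, 4 Å molecular sieves, 80 °C
Reagents that add atoms: none
Why: O-Alkylation of the phenol by the α-bromo ester, then DBU-mediated intramolecular aldol condensation onto the ortho aldehyde and dehydration (Rap–Stoermer-type benzofuran synthesis).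

Step 8
Reactants: 21 acetylacetone; 22 prenyl bromide (2 equiv)
Product: 26 2,12-dimethyltrideca-2,11-diene-6,8-dione, via dilithio pentane-2,4-dione 23 (not isolated), via lithium enolate of 8-methylnon-7-ene-2,4-dione 24 (not isolated), via dilithio 8-methylnon-7-ene-2,4-dione 25 (not isolated)
Conditions: LiN(i-Pr)2 (2.0 equiv), THF, −78 → 0 °C; 22 (1.0 equiv), −78 → 0 °C; LiN(i-Pr)2 (1.0 equiv), −78 → 0 °C; 22 (1.0 equiv); 1 M HCl
Reagents that add atoms: none
Why: Hauser-type γ-alkylation of a β-diketone dianion: the terminal carbanion is the reactive site and displaces the allylic bromide, and regeneration of the dianion at the remaining methyl group followed by a second alkylation gives the symmetric diketone.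

Step 9
Reactants: 20 ethyl (R)-7-(3-methylbut-3-en-2-yl)-4,6-bis(triisopropylsilyloxy)benzofuran-2-carboxylate; 26 2,12-dimethyltrideca-2,11-diene-6,8-dione (3 equiv)
Product: 28 1-[(R)-7-(3-methylbut-3-en-2-yl)-4,6-bis(triisopropylsilyloxy)benzofuran-2-yl]-2,6-bis(3-methylbut-2-enyl)hexane-1,3,5-trione (C2 of the chain unassigned, enolisable), via dilithio diketone 27 (not isolated)
Conditions: 26, LiN(i-Pr)2 (2.0 equiv per diketone), THF, 0 °C; then 20, −78 → 0 °C; AcOH, −78 °C
Reagents that add atoms: none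
Why: Claisen-type C-acylation of a β-diketone dianion at its terminal carbon by a non-enolisable heteroaryl ester (Hauser–Harris triketone synthesis); the excess dianion deprotonates the triketone as it forms, and since the diketone is symmetric only one triketone can arise.

Step 10
Reactants: 28 1-[(R)-7-(3-methylbut-3-en-2-yl)-4,6-bis(triisopropylsilyloxy)benzofuran-2-yl]-2,6-bis(3-methylbut-2-enyl)hexane-1,3,5-trione
Product: 29 (R)-2-[3,5-dihydroxy-2,6-bis(3-methylbut-2-enyl)phenyl]-7-(3-methylbut-3-en-2-yl)-4,6-bis(triisopropylsilyloxy)benzofuran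
Conditions: KOt-Bu (4 equiv), t-BuOH/THF, 50 °C, argon; AcOH
Reagents that add atoms: none
Why: In t-BuOK/t-BuOH the triketone is held as rapidly equilibrating enolates; the minor one with carbanion character at the terminal carbon C6 adds to the benzofuran-2-yl ketone C1, the aldolate loses hydroxide by E1cB elimination, and tautomerisation of the cyclohexenedione to the resorcinol makes the sequence irreversible. The closest known reaction type is the base-induced aldol cycloaromatisation of 2,4,6-triketones and of their 4-pyranone forms to 5-substituted resorcinols. The benzene ring is closed in a 6-(enolendo)-exo-trig mode by the C6–C1 bond, the only six-membered carbon–carbon closure open to the chain. No stereocentre is formed; the (R) centre on the benzofuran should be kept because its benzylic, allylic hydrogen sits between two ortho substituents on an electron-rich ring and is not removed by tert-butoxide at 50 °C. The step needs carbon–carbon closure in preference to oxygen closure and to retro-Claisen cleavage of the 2-alkyl-1,3-diketone: under base the hemiketal leading to the 4-pyranone cannot lose water and reverts, and the bulky alkoxide should not add to the ketones or attack the triisopropylsilyl ethers.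

Step 11
Reactants: 29 (R)-2-[3,5-dihydroxy-2,6-bis(3-methylbut-2-enyl)phenyl]-7-(3-methylbut-3-en-2-yl)-4,6-bis(triisopropylsilyloxy)benzofuran
Product: 30 5-[(R)-7-(3-methylbut-3-en-2-yl)-4,6-bis(triisopropylsilyloxy)benzofuran-2-yl]-2,2-dimethyl-6-(3-methylbut-2-enyl)-3-(phenylselanyl)chroman-7-ol (both C3 epimers)
Conditions: N-(phenylseleno)phthalimide (0.9 equiv), (+)-10-camphorsulfonic acid (10 mol %), CH2Cl2, −40 → 0 °C
Reagents that add atoms: N-(phenylseleno)phthalimide, O=C1c2ccccc2C(=O)N1[Se]c1ccccc1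
Why: Electrophilic selenoetherification: the seleniranium ion on a trisubstituted prenyl alkene is opened by the neighbouring phenol at the tertiary carbon (6-endo, Markovnikov) to give the 2,2-dimethylchroman; the two phenol–prenyl pairs are equivalent, so a slight deficit of reagent is used and unreacted 29 is recovered, while the isopropenyl group, which has no free nucleophile nearby, should only add the reagent reversibly, and the selenium-bearing carbon forms as both epimers and is erased in the next step.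

Step 12
Reactants: 30 the 3-(phenylselanyl)chroman
Product: 31 (R)-5-[7-(3-methylbut-3-en-2-yl)-4,6-bis(triisopropylsilyloxy)benzofuran-2-yl]-2,2-dimethyl-6-(3-methylbut-2-enyl)chroman-7-ol
Conditions: n-Bu3SnH, AIBN (cat.), PhMe, 80 °C
Reagents that add atoms: none
Why: Radical chain reduction of the alkyl phenyl selenide by the tin hydride; the secondary chroman radical has no alkene within reach and is simply reduced.

Step 13
Reactants: 31 the bis(triisopropylsilyl) chroman
Product: 32 (R)-2-[7-hydroxy-2,2-dimethyl-6-(3-methylbut-2-enyl)chroman-5-yl]-7-(3-methylbut-3-en-2-yl)benzofuran-4,6-diol (CNP0325834.1)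
Conditions: n-Bu4NF, AcOH, THF, 0 °C, argon
Reagents that add atoms: none
Why: Fluoride cleaves the two aryl silyl ethers under buffered, non-acidic conditions that should leave the ortho-prenylphenol, the isopropenyl group and the benzylic stereocentre untouched.

**Compound list**

1 | phloroglucinol | Oc1cc(O)cc(O)c1 | starting material
2 | 3,5-bis(triisopropylsilyloxy)phenol | Oc1cc(O[Si](C(C)C)(C(C)C)C(C)C)cc(O[Si](C(C)C)(C(C)C)C(C)C)c1 | intermediate
3 | 1-(methoxymethoxy)-3,5-bis(triisopropylsilyloxy)benzene | COCOc1cc(O[Si](C(C)C)(C(C)C)C(C)C)cc(O[Si](C(C)C)(C(C)C)C(C)C)c1 | intermediate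
4 | 2-lithio-1-(methoxymethoxy)-3,5-bis(triisopropylsilyloxy)benzene (not isolated) | [Li]c1c(OCOC)cc(O[Si](C(C)C)(C(C)C)C(C)C)cc1O[Si](C(C)C)(C(C)C)C(C)C | intermediate
5 | 2-[2-(methoxymethoxy)-4,6-bis(triisopropylsilyloxy)phenyl]-4,4,5,5-tetramethyl-1,3,2-dioxaborolane | CC1(C)OB(OC1(C)C)c1c(OCOC)cc(O[Si](C(C)C)(C(C)C)C(C)C)cc1O[Si](C(C)C)(C(C)C)C(C)C | intermediate
6 | ethyl 2,4,6-triisopropylbenzoate | CCOC(=O)c1c(C(C)C)cc(C(C)C)cc1C(C)C | starting material
7 | (R)-1-lithioethyl 2,4,6-triisopropylbenzoate, (+)-sparteine complex (not isolated) | C[C@@H]([Li])OC(=O)c1c(C(C)C)cc(C(C)C)cc1C(C)C | intermediate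
8 | lithium (R)-boronate complex of 5 and 7 (not isolated) | [Li+].C[C@@H]([B-]1(OC(C)(C)C(C)(C)O1)c1c(OCOC)cc(O[Si](C(C)C)(C(C)C)C(C)C)cc1O[Si](C(C)C)(C(C)C)C(C)C)OC(=O)c1c(C(C)C)cc(C(C)C)cc1C(C)C | intermediate
9 | (S)-2-{1-[2-(methoxymethoxy)-4,6-bis(triisopropylsilyloxy)phenyl]ethyl}-4,4,5,5-tetramethyl-1,3,2-dioxaborolane | C[C@H](B1OC(C)(C)C(C)(C)O1)c1c(OCOC)cc(O[Si](C(C)C)(C(C)C)C(C)C)cc1O[Si](C(C)C)(C(C)C)C(C)C | intermediate
10 | 2-bromopropene | C=C(C)Br | starting material
11 | isopropenyllithium (not isolated) | [Li]C(C)=C | intermediate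
12 | lithium (S)-isopropenyl boronate complex of 9 (not isolated) | [Li+].C=C(C)[B-]1(OC(C)(C)C(C)(C)O1)[C@@H](C)c1c(OCOC)cc(O[Si](C(C)C)(C(C)C)C(C)C)cc1O[Si](C(C)C)(C(C)C)C(C)C | intermediate
13 | 2-[(3R)-3-aryl-1-iodo-2-methylbutan-2-yl]-4,4,5,5-tetramethyl-1,3,2-dioxaborolane, aryl = 2-(methoxymethoxy)-4,6-bis(triisopropylsilyloxy)phenyl, both C2 epimers (not isolated) | ICC(C)(B1OC(C)(C)C(C)(C)O1)[C@@H](C)c1c(OCOC)cc(O[Si](C(C)C)(C(C)C)C(C)C)cc1O[Si](C(C)C)(C(C)C)C(C)C | intermediate
14 | (R)-1-(methoxymethoxy)-2-(3-methylbut-3-en-2-yl)-3,5-bis(triisopropylsilyloxy)benzene | C=C(C)[C@@H](C)c1c(OCOC)cc(O[Si](C(C)C)(C(C)C)C(C)C)cc1O[Si](C(C)C)(C(C)C)C(C)C | intermediate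
15 | (R)-6-lithio derivative of 14 (lithium between the acetal and a silyloxy group; not isolated) | C=C(C)[C@@H](C)c1c(OCOC)c([Li])c(O[Si](C(C)C)(C(C)C)C(C)C)cc1O[Si](C(C)C)(C(C)C)C(C)C | intermediate
16 | (R)-2-(methoxymethoxy)-3-(3-methylbut-3-en-2-yl)-4,6-bis(triisopropylsilyloxy)benzaldehyde (not isolated) | C=C(C)[C@@H](C)c1c(OCOC)c(C=O)c(O[Si](C(C)C)(C(C)C)C(C)C)cc1O[Si](C(C)C)(C(C)C)C(C)C | intermediate
17 | (R)-2-hydroxy-3-(3-methylbut-3-en-2-yl)-4,6-bis(triisopropylsilyloxy)benzaldehyde | C=C(C)[C@@H](C)c1c(O)c(C=O)c(O[Si](C(C)C)(C(C)C)C(C)C)cc1O[Si](C(C)C)(C(C)C)C(C)C | intermediate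
18 | ethyl bromoacetate | CCOC(=O)CBr | starting material
19 | ethyl (R)-2-[2-formyl-6-(3-methylbut-3-en-2-yl)-3,5-bis(triisopropylsilyloxy)phenoxy]acetate (not isolated) | C=C(C)[C@@H](C)c1c(OCC(=O)OCC)c(C=O)c(O[Si](C(C)C)(C(C)C)C(C)C)cc1O[Si](C(C)C)(C(C)C)C(C)C | intermediate
20 | ethyl (R)-7-(3-methylbut-3-en-2-yl)-4,6-bis(triisopropylsilyloxy)benzofuran-2-carboxylate | C=C(C)[C@@H](C)c1c(O[Si](C(C)C)(C(C)C)C(C)C)cc(O[Si](C(C)C)(C(C)C)C(C)C)c2cc(C(=O)OCC)oc12 | intermediate
21 | acetylacetone | CC(=O)CC(C)=O | starting material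
22 | prenyl bromide | BrCC=C(C)C | starting material
23 | dilithium dianion of pentane-2,4-dione (not isolated) | [Li+].[Li+].C=C([O-])C=C(C)[O-] | intermediate
24 | lithium enolate of 8-methylnon-7-ene-2,4-dione (not isolated) | [Li+].CC(=O)C=C([O-])CCC=C(C)C | intermediate
25 | dilithium dianion of 8-methylnon-7-ene-2,4-dione (not isolated) | [Li+].[Li+].C=C([O-])C=C([O-])CCC=C(C)C | intermediate
26 | 2,12-dimethyltrideca-2,11-diene-6,8-dione | CC(C)=CCCC(=O)CC(=O)CCC=C(C)C | intermediate
27 | dilithium dianion of 26 (not isolated) | [Li+].[Li+].CC(C)=CCC=C([O-])C=C([O-])CCC=C(C)C | intermediate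
28 | 1-[(R)-7-(3-methylbut-3-en-2-yl)-4,6-bis(triisopropylsilyloxy)benzofuran-2-yl]-2,6-bis(3-methylbut-2-enyl)hexane-1,3,5-trione | C=C(C)[C@@H](C)c1c(O[Si](C(C)C)(C(C)C)C(C)C)cc(O[Si](C(C)C)(C(C)C)C(C)C)c2cc(C(=O)C(CC=C(C)C)C(=O)CC(=O)CCC=C(C)C)oc12 | intermediate
29 | (R)-2-[3,5-dihydroxy-2,6-bis(3-methylbut-2-enyl)phenyl]-7-(3-methylbut-3-en-2-yl)-4,6-bis(triisopropylsilyloxy)benzofuran | C=C(C)[C@@H](C)c1c(O[Si](C(C)C)(C(C)C)C(C)C)cc(O[Si](C(C)C)(C(C)C)C(C)C)c2cc(-c3c(CC=C(C)C)c(O)cc(O)c3CC=C(C)C)oc12 | intermediate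
30 | 5-[(R)-7-(3-methylbut-3-en-2-yl)-4,6-bis(triisopropylsilyloxy)benzofuran-2-yl]-2,2-dimethyl-6-(3-methylbut-2-enyl)-3-(phenylselanyl)chroman-7-ol, both C3 epimers | C=C(C)[C@@H](C)c1c(O[Si](C(C)C)(C(C)C)C(C)C)cc(O[Si](C(C)C)(C(C)C)C(C)C)c2cc(-c3c(CC=C(C)C)c(O)cc4c3CC([Se]c5ccccc5)C(C)(C)O4)oc12 | intermediate
31 | (R)-5-[7-(3-methylbut-3-en-2-yl)-4,6-bis(triisopropylsilyloxy)benzofuran-2-yl]-2,2-dimethyl-6-(3-methylbut-2-enyl)chroman-7-ol | C=C(C)[C@@H](C)c1c(O[Si](C(C)C)(C(C)C)C(C)C)cc(O[Si](C(C)C)(C(C)C)C(C)C)c2cc(-c3c(CC=C(C)C)c(O)cc4c3CCC(C)(C)O4)oc12 | intermediate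
32 | (R)-2-[7-hydroxy-2,2-dimethyl-6-(3-methylbut-2-enyl)chroman-5-yl]-7-(3-methylbut-3-en-2-yl)benzofuran-4,6-diol | C=C(C)[C@@H](C)c1c(O)cc(O)c2cc(-c3c(CC=C(C)C)c(O)cc4c3CCC(C)(C)O4)oc12 | target

**Step count and risks**

Total: 13 steps. Longest linear sequence: 12 steps (steps 1–7, then 9–13); step 8 is a one-step side branch.

Steps most likely to fail:

1. Step 10. The terminal carbanion may fail to add to the hindered ketone, which is also deactivated by donation from the silyloxy groups through the benzofuran, so that retro-Claisen cleavage or desilylation takes over. Fallback, from the dilithio diketone 27 and the aryllithium 15, back at 29: the aldol is moved to a better acceptor and the benzofuran is built last. 27 is acylated with ethyl diethoxyacetate in place of 20 to give 1,1-diethoxy-3,7-bis(3-methylbut-2-enyl)heptane-2,4,6-trione F1, whose unconjugated dialkoxy ketone is closed with KOt-Bu as in step 10 to 5-(diethoxymethyl)-4,6-bis(3-methylbut-2-enyl)benzene-1,3-diol F2. Mild hydrolysis (pyridinium p-toluenesulfonate, acetone/water) gives 3,5-dihydroxy-2,6-bis(3-methylbut-2-enyl)benzaldehyde F3, and Ohira–Bestmann homologation (dimethyl (1-diazo-2-oxopropyl)phosphonate, K2CO3, MeOH) gives 5-ethynyl-4,6-bis(3-methylbut-2-enyl)benzene-1,3-diol F4. Separately, 15 is quenched with I2 to (R)-2-iodo-1-(methoxymethoxy)-6-(3-methylbut-3-en-2-yl)-3,5-bis(triisopropylsilyloxy)benzene F5, and methanolic HCl frees (R)-2-iodo-6-(3-methylbut-3-en-2-yl)-3,5-bis(triisopropylsilyloxy)phenol F6. Sonogashira coupling of F6 with F4 (PdCl2(PPh3)2, CuI, Et3N, DMF, 60 °C), with 5-endo-dig closure of the ortho-alkynylphenol in the same flask, should give 29.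

2. Step 4. Ate-complex formation at a boron atom flanked by two ortho oxygen substituents may be slow or incomplete, so that the lithiated ester decomposes first or enantiomeric purity is eroded. Fallback, from the aryllithium 4, back at 14: the stereocentre is set by copper-catalysed asymmetric allylic alkylation instead of boron homologation. 4 is formylated with DMF to 2-(methoxymethoxy)-4,6-bis(triisopropylsilyloxy)benzaldehyde F7. Wittig reaction with Ph3P=C(CH3)CO2Et gives ethyl (E)-3-[2-(methoxymethoxy)-4,6-bis(triisopropylsilyloxy)phenyl]-2-methylprop-2-enoate F8, i-Bu2AlH gives (E)-3-[2-(methoxymethoxy)-4,6-bis(triisopropylsilyloxy)phenyl]-2-methylprop-2-en-1-ol F9, and MsCl/LiCl/2,6-lutidine gives 2-[(E)-3-chloro-2-methylprop-1-enyl]-1-(methoxymethoxy)-3,5-bis(triisopropylsilyloxy)benzene F10. MeMgBr with catalytic copper thiophene-2-carboxylate (CuO2CC4H3S) and a chiral phosphoramidite ligand (CH2Cl2, −78 °C) then adds the methyl group SN2′ at the aryl-bearing carbon and should give 14; the ligand antipode is chosen for the (R) centre.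

3. Step 11. Over-reaction is the concern: closure of the second phenol–prenyl pair, or attack of the selenium electrophile on the isopropenyl group or on the activated ring carbon between the two phenols. Fallback, from the lithium enolate 24 (after the first alkylation in step 8) and the ester 20, back at 31: the two side chains are made different so that only one can cyclise. 24 is deprotonated again and alkylated with allyl bromide instead of the second prenyl bromide to give 2-methyldodeca-2,11-diene-6,8-dione F11. Acylation of its dianion with 20 as in step 9 gives the regioisomeric triketones 1-[(R)-7-(3-methylbut-3-en-2-yl)-4,6-bis(triisopropylsilyloxy)benzofuran-2-yl]-2-(3-methylbut-2-enyl)non-8-ene-1,3,5-trione F12 and 1-[(R)-7-(3-methylbut-3-en-2-yl)-4,6-bis(triisopropylsilyloxy)benzofuran-2-yl]-9-methyl-2-(prop-2-enyl)dec-8-ene-1,3,5-trione F13. Both converge in the aldol closure of step 10 on one product, (R)-2-[2-allyl-3,5-dihydroxy-6-(3-methylbut-2-enyl)phenyl]-7-(3-methylbut-3-en-2-yl)-4,6-bis(triisopropylsilyloxy)benzofuran F14. N-(Phenylseleno)phthalimide should then react only at the trisubstituted alkene to give 6-allyl-5-[(R)-7-(3-methylbut-3-en-2-yl)-4,6-bis(triisopropylsilyloxy)benzofuran-2-yl]-2,2-dimethyl-3-(phenylselanyl)chroman-7-ol F15, and n-Bu3SnH/AIBN gives (R)-6-allyl-5-[7-(3-methylbut-3-en-2-yl)-4,6-bis(triisopropylsilyloxy)benzofuran-2-yl]-2,2-dimethylchroman-7-ol F16. Cross-metathesis with 2-methylbut-2-ene (second-generation Grubbs catalyst, RuCl2(=CHPh)(PCy3)(1,3-dimesitylimidazolidin-2-ylidene)) converts the allyl group into the prenyl group of 31; the hindered isopropenyl group should not take part.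

**Further compounds**

F1 | step 10 | 1,1-diethoxy-3,7-bis(3-methylbut-2-enyl)heptane-2,4,6-trione | CCOC(OCC)C(=O)C(CC=C(C)C)C(=O)CC(=O)CCC=C(C)C
F2 | step 10 | 5-(diethoxymethyl)-4,6-bis(3-methylbut-2-enyl)benzene-1,3-diol | CCOC(OCC)c1c(CC=C(C)C)c(O)cc(O)c1CC=C(C)C
F3 | step 10 | 3,5-dihydroxy-2,6-bis(3-methylbut-2-enyl)benzaldehyde | O=Cc1c(CC=C(C)C)c(O)cc(O)c1CC=C(C)C
F4 | step 10 | 5-ethynyl-4,6-bis(3-methylbut-2-enyl)benzene-1,3-diol | C#Cc1c(CC=C(C)C)c(O)cc(O)c1CC=C(C)C
F5 | step 10 | (R)-2-iodo-1-(methoxymethoxy)-6-(3-methylbut-3-en-2-yl)-3,5-bis(triisopropylsilyloxy)benzene | C=C(C)[C@@H](C)c1c(OCOC)c(I)c(O[Si](C(C)C)(C(C)C)C(C)C)cc1O[Si](C(C)C)(C(C)C)C(C)C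
F6 | step 10 | (R)-2-iodo-6-(3-methylbut-3-en-2-yl)-3,5-bis(triisopropylsilyloxy)phenol | C=C(C)[C@@H](C)c1c(O)c(I)c(O[Si](C(C)C)(C(C)C)C(C)C)cc1O[Si](C(C)C)(C(C)C)C(C)C
F7 | step 4 | 2-(methoxymethoxy)-4,6-bis(triisopropylsilyloxy)benzaldehyde | O=Cc1c(OCOC)cc(O[Si](C(C)C)(C(C)C)C(C)C)cc1O[Si](C(C)C)(C(C)C)C(C)C
F8 | step 4 | ethyl (E)-3-[2-(methoxymethoxy)-4,6-bis(triisopropylsilyloxy)phenyl]-2-methylprop-2-enoate | CCOC(=O)/C(C)=C/c1c(OCOC)cc(O[Si](C(C)C)(C(C)C)C(C)C)cc1O[Si](C(C)C)(C(C)C)C(C)C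
F9 | step 4 | (E)-3-[2-(methoxymethoxy)-4,6-bis(triisopropylsilyloxy)phenyl]-2-methylprop-2-en-1-ol | OC/C(C)=C/c1c(OCOC)cc(O[Si](C(C)C)(C(C)C)C(C)C)cc1O[Si](C(C)C)(C(C)C)C(C)C
F10 | step 4 | 2-[(E)-3-chloro-2-methylprop-1-enyl]-1-(methoxymethoxy)-3,5-bis(triisopropylsilyloxy)benzene | ClC/C(C)=C/c1c(OCOC)cc(O[Si](C(C)C)(C(C)C)C(C)C)cc1O[Si](C(C)C)(C(C)C)C(C)C
F11 | step 11 | 2-methyldodeca-2,11-diene-6,8-dione | CC(C)=CCCC(=O)CC(=O)CCC=C
F12 | step 11 | 1-[(R)-7-(3-methylbut-3-en-2-yl)-4,6-bis(triisopropylsilyloxy)benzofuran-2-yl]-2-(3-methylbut-2-enyl)non-8-ene-1,3,5-trione | C=C(C)[C@@H](C)c1c(O[Si](C(C)C)(C(C)C)C(C)C)cc(O[Si](C(C)C)(C(C)C)C(C)C)c2cc(C(=O)C(CC=C(C)C)C(=O)CC(=O)CCC=C)oc12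
F13 | step 11 | 1-[(R)-7-(3-methylbut-3-en-2-yl)-4,6-bis(triisopropylsilyloxy)benzofuran-2-yl]-9-methyl-2-(prop-2-enyl)dec-8-ene-1,3,5-trione | C=C(C)[C@@H](C)c1c(O[Si](C(C)C)(C(C)C)C(C)C)cc(O[Si](C(C)C)(C(C)C)C(C)C)c2cc(C(=O)C(CC=C)C(=O)CC(=O)CCC=C(C)C)oc12
F14 | step 11 | (R)-2-[2-allyl-3,5-dihydroxy-6-(3-methylbut-2-enyl)phenyl]-7-(3-methylbut-3-en-2-yl)-4,6-bis(triisopropylsilyloxy)benzofuran | C=C(C)[C@@H](C)c1c(O[Si](C(C)C)(C(C)C)C(C)C)cc(O[Si](C(C)C)(C(C)C)C(C)C)c2cc(-c3c(CC=C)c(O)cc(O)c3CC=C(C)C)oc12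
F15 | step 11 | 6-allyl-5-[(R)-7-(3-methylbut-3-en-2-yl)-4,6-bis(triisopropylsilyloxy)benzofuran-2-yl]-2,2-dimethyl-3-(phenylselanyl)chroman-7-ol, both C3 epimers | C=C(C)[C@@H](C)c1c(O[Si](C(C)C)(C(C)C)C(C)C)cc(O[Si](C(C)C)(C(C)C)C(C)C)c2cc(-c3c(CC=C)c(O)cc4c3CC([Se]c5ccccc5)C(C)(C)O4)oc12
F16 | step 11 | (R)-6-allyl-5-[7-(3-methylbut-3-en-2-yl)-4,6-bis(triisopropylsilyloxy)benzofuran-2-yl]-2,2-dimethylchroman-7-ol | C=C(C)[C@@H](C)c1c(O[Si](C(C)C)(C(C)C)C(C)C)cc(O[Si](C(C)C)(C(C)C)C(C)C)c2cc(-c3c(CC=C)c(O)cc4c3CCC(C)(C)O4)oc12
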